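**Strategy.** Ring C of the flavanone is disconnected at the aryl ketone bond C4–C4a and at the aryl ether bond O1–C8a. This gives a ring A aryne and an open-chain (S)-3-aryl-3-hydroxypropanoic morpholine amide that already carries the geranylated ring B and the C2 stereocentre. In the key step the potassium alkoxide adds to 3,5-bis(methoxymethoxy)benzyne and the resulting aryl anion closes the pyranone ring by attacking the amide carbonyl. The step exploits the C5 oxygen of ring A: placed next to the aryne carbon C4a, it steers the alkoxide to C8a and leaves the carbanion on C4a, poised for 6-exo-trig attack on C4. Acidic removal of three MOM groups then gives the target.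

Key step: step 8

Remark on the chemistry: "geranyl" means (2E)-3,7-dimethylocta-2,6-dien-1-yl and MOM means methoxymethyl throughout; flavanone numbering (O1, C2, C3, C4, C4a, C5 to C8, C8a) is used; in-flask anions are drawn with the cation of the base that forms them, and 18-crown-6 and LiCl are treated as unchanged additives.

**Route**

Step 1
Reactants: 1 methyl 4-hydroxy-3-iodobenzoate
Product: 2 methyl 3-iodo-4-(methoxymethoxy)benzoate
Conditions: NaH, MOMCl, DMF, 0 °C → rt
Reagents that add atoms: chloromethyl methyl ether, COCCl
Why: Williamson-type O-alkylation of the sodium phenoxide with the hard electrophile MOMCl should protect the phenol without touching the ester or the aryl iodide.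

Step 2
Reactants: 2 methyl 3-iodo-4-(methoxymethoxy)benzoate; 3 geranyl bromide, (E)-1-bromo-3,7-dimethylocta-2,6-diene
Product: 5 methyl 3-geranyl-4-(methoxymethoxy)benzoate, via arylmagnesium chloride 4 (not isolated)
Conditions: i-PrMgCl·LiCl, THF, −40 °C; then CuBr·SMe2 (10 mol%), 3, −40 → 0 °C
Reagents that add atoms: none
Why: Iodine–magnesium exchange, accelerated by the ortho OMOM group and tolerated by the ester at −40 °C, followed by copper-catalysed allylic substitution at the primary carbon of geranyl bromide, should give the linear aryl–allyl product with the (E)-alkene retained.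

Step 3
Reactants: 5 methyl 3-geranyl-4-(methoxymethoxy)benzoate; 6 N-acetylmorpholine
Product: 8 1-[3-geranyl-4-(methoxymethoxy)phenyl]-3-morpholinopropane-1,3-dione, via lithium amide enolate 7 (not isolated)
Conditions: LiN(i-Pr)2 (2.2 equiv), 6 (2.2 equiv), THF, −78 °C; then 5, −78 → 0 °C; AcOH quench
Reagents that add atoms: none
Why: Crossed Claisen condensation of the amide enolate with the non-enolisable benzoate should stop at the β-keto amide because the product is deprotonated by the excess enolate.

Step 4
Reactants: 8 1-[3-geranyl-4-(methoxymethoxy)phenyl]-3-morpholinopropane-1,3-dione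
Product: 9 (S)-3-[3-geranyl-4-(methoxymethoxy)phenyl]-3-hydroxy-1-morpholinopropan-1-one
Conditions: RuCl(p-cymene)[(S,S)-TsDPEN] (1 mol%), HCO2H/Et3N (5:2), DMF, rt
Reagents that add atoms: none
Why: Noyori-type asymmetric transfer hydrogenation of the aryl ketone should set the C2 carbinol centre as (S) through the (S,S)-TsDPEN ligand, in the sense established for aryl alkyl ketones, and leave the geranyl alkenes and the MOM ether untouched.

Step 5
Reactants: 10 phloroglucinol
Product: 11 3,5-bis(methoxymethoxy)phenol
Conditions: NaH (2 equiv), MOMCl (2 equiv), DMF, 0 °C → rt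
Reagents that add atoms: chloromethyl methyl ether, COCCl
Why: Statistical double Williamson-type O-alkylation of the symmetric triol should give the bis-ether as the main component, separable by chromatography from the mono- and tris-ethers.

Step 6
Reactants: 11 3,5-bis(methoxymethoxy)phenol
Product: 12 2-bromo-3,5-bis(methoxymethoxy)phenol
Conditions: NBS (1.0 equiv), CH2Cl2, −78 → −20 °C
Reagents that add atoms: N-bromosuccinimide, O=C1CCC(=O)N1Br
Why: Electrophilic aromatic bromination should go ortho to the free hydroxyl (C2), which can deliver NBS by hydrogen bonding and is less hindered than C4 between two OMOM groups, and one equivalent at low temperature limits over-bromination.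

Step 7
Reactants: 12 2-bromo-3,5-bis(methoxymethoxy)phenol
Product: 16 3,5-bis(methoxymethoxy)-2-(trimethylsilyl)phenyl trifluoromethanesulfonate, via aryl silyl ether 13 (not isolated), via aryllithium 14 (not isolated), via lithium phenoxide 15 (not isolated)
Conditions: (Me3Si)2NH, THF, 65 °C, then evaporate; n-BuLi, THF, −100 → −80 °C; Tf2O, −100 °C → rt
Reagents that add atoms: hexamethyldisilazane, C[Si](C)(C)N[Si](C)(C)C; trifluoromethanesulfonic anhydride, O=S(=O)(OS(=O)(=O)C(F)(F)F)C(F)(F)F
Why: O-silylation, bromine–lithium exchange (faster than ortho-lithiation at −100 °C), retro-Brook 1,3-migration of silicon from oxygen to the lithiated carbon and triflation of the released phenoxide form the standard sequence to 2-silylaryl triflates.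

Step 8
Reactants: 9 (S)-3-[3-geranyl-4-(methoxymethoxy)phenyl]-3-hydroxy-1-morpholinopropan-1-one; 16 3,5-bis(methoxymethoxy)-2-(trimethylsilyl)phenyl trifluoromethanesulfonate
Product: 21 (S)-5,7-bis(methoxymethoxy)-2-[3-geranyl-4-(methoxymethoxy)phenyl]chroman-4-one, via potassium alkoxide 17 (not isolated), via aryne 18 (not isolated), via arylpotassium 19 (not isolated), via hemiaminal alkoxide 20 (not isolated)
Conditions: KH, 18-crown-6, THF, 0 °C; then 16 (1.5 equiv), KF, THF, 0 °C → rt; AcOH, 0 °C
Reagents that add atoms: none
Why: Proposed new method: KF/18-crown-6 strips the silyl group of 16 to give aryne 18, the pre-formed alkoxide 17 adds to the aryne carbon remote from the flanking OMOM group (the future C8a), and the aryl anion 19, held on C4a between two oxygen substituents, attacks the morpholine amide carbonyl to give hemiaminal alkoxide 20, which should not collapse until the acetic acid quench releases morpholine and ketone 21. The closest known reaction types are the fluoride-triggered aryne annulation of salicylate esters to xanthones (O-addition to the aryne, then intramolecular acyl substitution by the aryl anion) and the Parham cyclization of aryl anions onto tethered amides, and what is new is an aliphatic secondary alkoxide as the aryne nucleophile with a β-amide as the internal acceptor. The pyranone ring closes in a 6-exo-trig mode at C4. No stereocentre is created, because C2 comes from 9 with retention (its C–O bond is never broken) and the transient C4 centre of 20 disappears on work-up. The step needs O-attack at C8a, secured by the inductive polarisation of the aryne by the C5 oxygen, acylation instead of protonation of 19, secured by an aprotic medium with the alkoxide made beforehand with KH, and configurational stability at C2, secured because 20 keeps C4 masked so that no enolisable β-aryloxy ketone meets base. An ene reaction of the aryne with the geranyl alkenes is expected to be slower than the anionic addition.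

Step 9
Reactants: 21 (S)-5,7-bis(methoxymethoxy)-2-[3-geranyl-4-(methoxymethoxy)phenyl]chroman-4-one
Product: 22 (S)-5,7-dihydroxy-2-(3-geranyl-4-hydroxyphenyl)chroman-4-one
Conditions: HCl (3 M in MeOH), THF, rt → 40 °C
Reagents that add atoms: none
Why: Acid-catalysed acetal exchange with methanol should remove all three MOM groups under conditions mild enough to spare the ortho-geranyl phenol from chroman formation and the C2 centre from ring-opening epimerisation.

**Compound list**

1 | methyl 4-hydroxy-3-iodobenzoate | COC(=O)c1ccc(O)c(I)c1 | starting material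
2 | methyl 3-iodo-4-(methoxymethoxy)benzoate | COC(=O)c1ccc(OCOC)c(I)c1 | intermediate
3 | geranyl bromide, (E)-1-bromo-3,7-dimethylocta-2,6-diene | CC(C)=CCC/C(C)=C/CBr | starting material
4 | [5-(methoxycarbonyl)-2-(methoxymethoxy)phenyl]magnesium chloride | COC(=O)c1ccc(OCOC)c([Mg]Cl)c1 | intermediate (not isolated)
5 | methyl 3-geranyl-4-(methoxymethoxy)benzoate | CC(C)=CCC/C(C)=C/Cc1cc(C(=O)OC)ccc1OCOC | intermediate
6 | N-acetylmorpholine (1-morpholinoethan-1-one) | CC(=O)N1CCOCC1 | starting material
7 | lithium enolate of N-acetylmorpholine | C=C(O[Li])N1CCOCC1 | intermediate (not isolated)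
8 | 1-[3-geranyl-4-(methoxymethoxy)phenyl]-3-morpholinopropane-1,3-dione | CC(C)=CCC/C(C)=C/Cc1cc(C(=O)CC(=O)N2CCOCC2)ccc1OCOC | intermediate
9 | (S)-3-[3-geranyl-4-(methoxymethoxy)phenyl]-3-hydroxy-1-morpholinopropan-1-one | CC(C)=CCC/C(C)=C/Cc1cc([C@@H](O)CC(=O)N2CCOCC2)ccc1OCOC | intermediate
10 | phloroglucinol (benzene-1,3,5-triol) | Oc1cc(O)cc(O)c1 | starting material
11 | 3,5-bis(methoxymethoxy)phenol | COCOc1cc(O)cc(OCOC)c1 | intermediate
12 | 2-bromo-3,5-bis(methoxymethoxy)phenol | COCOc1cc(O)c(Br)c(OCOC)c1 | intermediate
13 | [2-bromo-3,5-bis(methoxymethoxy)phenoxy]trimethylsilane | COCOc1cc(O[Si](C)(C)C)c(Br)c(OCOC)c1 | intermediate (not isolated)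
14 | [2-lithio-3,5-bis(methoxymethoxy)phenoxy]trimethylsilane | COCOc1cc(O[Si](C)(C)C)c([Li])c(OCOC)c1 | intermediate (not isolated)
15 | lithium 3,5-bis(methoxymethoxy)-2-(trimethylsilyl)phenoxide | COCOc1cc(O[Li])c([Si](C)(C)C)c(OCOC)c1 | intermediate (not isolated)
16 | 3,5-bis(methoxymethoxy)-2-(trimethylsilyl)phenyl trifluoromethanesulfonate | COCOc1cc(OS(=O)(=O)C(F)(F)F)c([Si](C)(C)C)c(OCOC)c1 | intermediate
17 | potassium alkoxide of 9 | CC(C)=CCC/C(C)=C/Cc1cc([C@@H]([O-])CC(=O)N2CCOCC2)ccc1OCOC.[K+] | intermediate (not isolated)
18 | 3,5-bis(methoxymethoxy)benzyne | COCOC1=CC(OCOC)=CC#C1 | intermediate (not isolated)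
19 | (S)-3-[3-geranyl-4-(methoxymethoxy)phenyl]-3-[3,5-bis(methoxymethoxy)-2-potassiophenoxy]-1-morpholinopropan-1-one | CC(C)=CCC/C(C)=C/Cc1cc([C@H](CC(=O)N2CCOCC2)Oc2cc(OCOC)cc(OCOC)c2[K])ccc1OCOC | intermediate (not isolated)
20 | potassium (2S)-2-[3-geranyl-4-(methoxymethoxy)phenyl]-5,7-bis(methoxymethoxy)-4-morpholinochroman-4-olate (C4 epimers) | CC(C)=CCC/C(C)=C/Cc1cc([C@@H]2CC([O-])(N3CCOCC3)c3c(OCOC)cc(OCOC)cc3O2)ccc1OCOC.[K+] | intermediate (not isolated)
21 | (S)-5,7-bis(methoxymethoxy)-2-[3-geranyl-4-(methoxymethoxy)phenyl]chroman-4-one | CC(C)=CCC/C(C)=C/Cc1cc([C@@H]2CC(=O)c3c(OCOC)cc(OCOC)cc3O2)ccc1OCOC | intermediate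
22 | (S)-5,7-dihydroxy-2-(3-geranyl-4-hydroxyphenyl)chroman-4-one | CC(C)=CCC/C(C)=C/Cc1cc([C@@H]2CC(=O)c3c(O)cc(O)cc3O2)ccc1O | target

**Totals**

Total step count: 9. Longest linear sequence: 6 steps (steps 1, 2, 3, 4, 8, 9); the ring A branch (steps 5, 6, 7) joins at step 8.

**Steps most likely to fail**

1. Step 8 (aryne annulation). The aryl anion may be protonated or silylated before it reaches the amide carbonyl, or the aryne may be consumed by an ene reaction with the geranyl chain, so that uncyclised ethers result. The fallback uses known chemistry and closes the same C4–C4a bond; it sets out from β-keto amide 8 and bromophenol 12 and comes back at 21. Transfer hydrogenation of 8 with the enantiomeric catalyst RuCl(p-cymene)[(R,R)-TsDPEN] in HCO2H/Et3N would give (R)-hydroxy amide F1. Mitsunobu etherification of F1 with 12 (PPh3, DIAD, toluene, 0 °C) should give, with inversion, (S)-bromoaryl ether F2. Bromine–lithium exchange (n-BuLi, THF, −100 °C) would give aryllithium F3, which undergoes Parham cyclization onto the morpholine amide to lithium hemiaminal alkoxide F4; an AcOH quench then releases 21.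

2. Step 2 (geranylation). Substitution at the tertiary terminus of the allyl system or loss of the (E)-geometry may compete with the linear coupling. The fallback sets out from iodide 2 and comes back at 5. Miyaura borylation of 2 (B2pin2, Pd(dppf)Cl2, KOAc, dioxane, 80 °C) would give pinacol boronate F5. Suzuki–Miyaura coupling of F5 with geranyl bromide 3 (Pd(PPh3)4, K2CO3, THF/H2O, 60 °C) should give the linear product, because reductive elimination from the allylpalladium intermediate occurs at its unsubstituted terminus.

3. Step 6 (bromination). Bromination para to the hydroxyl group, or a second bromination, may erode the supply of the ortho isomer. The fallback replaces electrophilic substitution by directed ortho-metalation; it sets out from phenol 11 and comes back at 16, bypassing 12 and step 7. O-Carbamoylation of 11 (NaH, ClCONEt2, THF) would give diethylcarbamate F6. Lithiation between the carbamate and the neighbouring OMOM group (s-BuLi, TMEDA, THF, −78 °C) and a TMSCl quench would give silyl carbamate F7. Reductive carbamate cleavage with Cp2Zr(H)Cl (THF, rt) would give silyl phenol F8, and triflation (Tf2O, pyridine, CH2Cl2, 0 °C) gives 16.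

Further compounds
F1 | step 8 | (R)-3-[3-geranyl-4-(methoxymethoxy)phenyl]-3-hydroxy-1-morpholinopropan-1-one | CC(C)=CCC/C(C)=C/Cc1cc([C@H](O)CC(=O)N2CCOCC2)ccc1OCOC
F2 | step 8 | (S)-3-[2-bromo-3,5-bis(methoxymethoxy)phenoxy]-3-[3-geranyl-4-(methoxymethoxy)phenyl]-1-morpholinopropan-1-one | CC(C)=CCC/C(C)=C/Cc1cc([C@H](CC(=O)N2CCOCC2)Oc2cc(OCOC)cc(OCOC)c2Br)ccc1OCOC
F3 | step 8 | (S)-3-[2-lithio-3,5-bis(methoxymethoxy)phenoxy]-3-[3-geranyl-4-(methoxymethoxy)phenyl]-1-morpholinopropan-1-one | CC(C)=CCC/C(C)=C/Cc1cc([C@H](CC(=O)N2CCOCC2)Oc2cc(OCOC)cc(OCOC)c2[Li])ccc1OCOC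
F4 | step 8 | lithium (2S)-2-[3-geranyl-4-(methoxymethoxy)phenyl]-5,7-bis(methoxymethoxy)-4-morpholinochroman-4-olate | CC(C)=CCC/C(C)=C/Cc1cc([C@@H]2CC(O[Li])(N3CCOCC3)c3c(OCOC)cc(OCOC)cc3O2)ccc1OCOC
F5 | step 2 | methyl 4-(methoxymethoxy)-3-(4,4,5,5-tetramethyl-1,3,2-dioxaborolan-2-yl)benzoate | COC(=O)c1ccc(OCOC)c(B2OC(C)(C)C(C)(C)O2)c1
F6 | step 6 | 3,5-bis(methoxymethoxy)phenyl N,N-diethylcarbamate | CCN(CC)C(=O)Oc1cc(OCOC)cc(OCOC)c1
F7 | step 6 | 3,5-bis(methoxymethoxy)-2-(trimethylsilyl)phenyl N,N-diethylcarbamate | CCN(CC)C(=O)Oc1cc(OCOC)cc(OCOC)c1[Si](C)(C)C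
F8 | step 6 | 3,5-bis(methoxymethoxy)-2-(trimethylsilyl)phenol | COCOc1cc(O)c([Si](C)(C)C)c(OCOC)c1
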